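The quinone ring is cut at C2–C3, the bond joining its two methyl-bearing carbons. These carbons are the α-carbons of the C1 and C4 carbonyls, so the bond is that of a 1,4-dicarbonyl and can come from oxidative coupling of two enol ethers held cis by the C5=C6 alkene. The precursor is acyclic: the bis(silyl dienol ether) of a (Z)-oct-4-ene-3,6-dione carrying the side chain, unmasked from a 2,5-diethylfuran with singlet oxygen. One anodic operation closes the ring, aromatizes it and leaves the quinone. The (7S,11S) chain comes from iridium-catalysed asymmetric hydrogenation of (E,E)-farnesylacetone; carboalumination fixes the (E)-alkene.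

Key step: step 10

Remark on the chemistry: the two side-chain stereocenters of the SMILES read as 7S,11S, the mirror image of the chain of natural phytol, so the chain is built by asymmetric catalysis and not taken from natural phytol. The ligand antipode for step 2 is the mirror image of the one that serves the natural 6R,10R series on this substrate class; the sense should be confirmed against the 6R,10R ketone available by ozonolysis of natural phytol.

Step 1
Reactants: 1 (2E,6E)-farnesyl bromide; 2 ethyl acetoacetate
Product: 4 (5E,9E)-6,10,14-trimethylpentadeca-5,9,13-trien-2-one (farnesylacetone), via β-keto ester 3 (not isolated)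
Conditions: 2 (1.5 equiv), NaOEt, EtOH, 0 °C → 20 °C; then 2 M NaOH, 60 °C; then 1 M HCl to pH 3, 50 °C
Reagents that add atoms: none
Why: Acetoacetic ester synthesis: the soft sodium enolate of 2 displaces the primary allylic bromide by SN2 without touching the two (E)-alkenes, and saponification of 3 followed by decarboxylation of the β-keto acid leaves the methyl ketone.

Step 2
Reactants: 4 (5E,9E)-farnesylacetone
Product: 5 (6S,10S)-6,10,14-trimethylpentadecan-2-one
Conditions: H2 (50 bar), [Ir(cod)(L)][B(C6H3(CF3)2)4] (1 mol %), CH2Cl2, 25 °C; L = enantiopure 2-phenyl-7-[bis(2-methylphenyl)phosphanyloxy]-6,7-dihydro-5H-cyclopenta[b]pyridine, antipode chosen to give 6S,10S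
Reagents that add atoms: none
Why: Iridium N,P-ligand catalysed asymmetric hydrogenation of unfunctionalized trisubstituted olefins: the catalyst distinguishes the enantiotopic faces of the two (E)-alkenes by their substitution pattern alone and so should set C6 and C10 in the same sense under catalyst control, while the isopropylidene end becomes isopropyl and the ketone is left alone.

Step 3
Reactants: 5 (6S,10S)-6,10,14-trimethylpentadecan-2-one
Product: 7 (6S,10S)-6,10,14-trimethylpentadec-1-yne, via enol phosphate 6 (not isolated)
Conditions: LiN(iPr)2 (1.1 equiv), THF, −78 °C; ClP(O)(OEt)2, −78 °C → 20 °C; then LiN(iPr)2 (2.3 equiv), THF, −78 °C → 20 °C; H2O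
Reagents that add atoms: none
Why: Methyl ketone to terminal alkyne conversion: kinetic enolization at the methyl group and O-phosphorylation give enol phosphate 6, from which LiN(iPr)2 eliminates diethyl phosphate to the lithium acetylide, the non-acidic remote stereocenters being untouched.

Step 4
Reactants: 8 ethyl 3-oxopentanoate; 9 1-bromobutan-2-one
Product: 11 ethyl 2,5-diethylfuran-3-carboxylate, via diketo ester 10 (not isolated)
Conditions: NaH (1.05 equiv), THF, 0 °C, then 9, 0 °C → 20 °C; then TsOH·H2O (0.3 equiv), toluene, reflux with a Dean–Stark trap (THF distilled off)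
Reagents that add atoms: none
Why: C-Alkylation of the β-keto ester enolate by the α-bromo ketone gives 1,4-diketone 10, whose acid-catalysed cyclodehydration (Paal–Knorr furan synthesis) fixes the 2,5-diethyl-3-ester pattern without regiochemical ambiguity.

Step 5
Reactants: 11 ethyl 2,5-diethylfuran-3-carboxylate
Product: 12 (2,5-diethylfuran-3-yl)methanol
Conditions: LiAlH4, Et2O, 0 °C; aqueous NaOH work-up
Reagents that add atoms: none
Why: LiAlH4 reduction of the ester to the primary alcohol, the furan ring being inert to hydride.

Step 6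
Reactants: 12 (2,5-diethylfuran-3-yl)methanol
Product: 13 3-(chloromethyl)-2,5-diethylfuran
Conditions: PPh3, N-chlorosuccinimide, THF, 0 °C; pentane trituration, filtration; used crude at once
Reagents that add atoms: N-chlorosuccinimide, ClN1C(=O)CCC1=O
Why: Appel-type chlorination through the alkoxyphosphonium ion under neutral conditions that spare the acid-sensitive furan; the ionizable furylmethyl chloride is used at once without chromatography.

Step 7
Reactants: 7 (6S,10S)-6,10,14-trimethylpentadec-1-yne; 13 3-(chloromethyl)-2,5-diethylfuran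
Product: 15 2,5-diethyl-3-[(2E,7S,11S)-3,7,11,15-tetramethylhexadec-2-en-1-yl]furan, via alkenylalane 14 (not isolated)
Conditions: 7, AlMe3 (2.0 equiv), Cp2ZrCl2 (0.2 equiv), ClCH2CH2Cl, 0 °C → 20 °C; volatiles removed in vacuo, THF; then 13 (0.9 equiv), Pd(PPh3)4 (3 mol %), THF, 0 °C → 20 °C
Reagents that add atoms: trimethylaluminium, C[Al](C)C
Why: Zr-catalysed syn-methylalumination of the terminal alkyne places the new methyl and the aluminium cis on the alkene, and Pd-catalysed cross-coupling of alkenylalane 14 with the heterobenzylic chloride (Negishi-type coupling) proceeds with retention, so the (2E) geometry of the side chain follows from the syn addition.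

Step 8
Reactants: 15 2,5-diethyl-3-[(2E,7S,11S)-3,7,11,15-tetramethylhexadec-2-en-1-yl]furan
Product: 17 (4Z)-4-[(2E,7S,11S)-3,7,11,15-tetramethylhexadec-2-en-1-yl]oct-4-ene-3,6-dione, via endoperoxide 16 (not isolated)
Conditions: O2, tetraphenylporphyrin (cat.), white LED, CH2Cl2, −78 °C, stopped at one equivalent of O2; then Me2S (2 equiv), −78 °C → 0 °C, dark
Reagents that add atoms: dioxygen, O=O
Why: Photooxygenation: singlet oxygen adds [4+2] across the electron-rich 2,5-dialkylfuran much faster than it attacks the isolated trisubstituted alkene, and Me2S reduction of endoperoxide 16 unmasks the ene-dione with the (Z) geometry dictated by the former ring.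

Step 9
Reactants: 17 (4Z)-4-[(2E,7S,11S)-3,7,11,15-tetramethylhexadec-2-en-1-yl]oct-4-ene-3,6-dione
Product: 18 (2Z,4Z,6Z)-3,6-bis(tert-butyldimethylsilyloxy)-4-[(2E,7S,11S)-3,7,11,15-tetramethylhexadec-2-en-1-yl]octa-2,4,6-triene
Conditions: TBSOTf (2.4 equiv), iPr2NEt (3.0 equiv), CH2Cl2, −78 °C → −30 °C; cold NaHCO3 work-up, filtration through basic alumina, stored at −20 °C
Reagents that add atoms: tert-butyldimethylsilyl trifluoromethanesulfonate, CC(C)(C)[Si](C)(C)OS(=O)(=O)C(F)(F)F
Why: Soft enolization (silyl triflate and hindered amine): each carbonyl is O-silylated and deprotonated at its own ethyl CH2 under kinetic control, the enol ether geometry being (Z) to keep the methyl away from the triene backbone, and the low temperature should suppress deprotonation at the doubly allylic side-chain CH2 and thermal ring closure.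

Step 10
Reactants: 18 (2Z,4Z,6Z)-3,6-bis(tert-butyldimethylsilyloxy)-4-[(2E,7S,11S)-3,7,11,15-tetramethylhexadec-2-en-1-yl]octa-2,4,6-triene
Product: 21 2,3-dimethyl-5-[(2E,7S,11S)-3,7,11,15-tetramethylhexadec-2-en-1-yl]cyclohexa-2,5-diene-1,4-dione, via ene-1,4-dione 19 (not isolated), via hydroquinone 20 (not isolated)
Conditions: divided cell (glass frit), reticulated vitreous carbon anode, Pt cathode, constant current, 4.2 F/mol, LiClO4 (0.1 M), 2,6-lutidine (5 equiv), CH2Cl2/MeOH 4:1, 0 °C → 20 °C
Reagents that add atoms: none
Why: Proposed new method: one-electron oxidation at the anode of the electron-rich 3,6-bis(silyloxy)triene, which should be oxidized well before the isolated side-chain alkene, gives a radical cation whose two enol ether termini (the CH(Me) carbons) are held within bonding distance by the (4Z)-alkene and join to form the C2–C3 bond of the ring. A second electron transfer and methanolysis of the two silyl oxocarbenium ions give ene-1,4-dione 19, which enolizes under 2,6-lutidine to hydroquinone 20 and is oxidized at the same anode by two further electrons to the quinone (4 F/mol in all). The closest known reaction type is the intramolecular anodic olefin coupling of two enol ethers, together with the oxidative coupling of bis(silyl enol ethers) to 1,4-diketones; new is its use on the bis(dienol ether) of a cis-enedione with aromatization in the same flask. The six-membered ring closes in a 6-endo-trig mode, equivalent to the 1,6-closure of a hexatriene radical cation. The two CH(Me) stereocenters of 19 are uncontrolled and immaterial because both become sp2 on enolization, and the side-chain stereocenters and the (2E)-alkene are not involved. The step needs 1,6-closure to outrun 5-exo attack of the side-chain alkene on the radical cation and proton loss from the doubly allylic CH2; the much higher nucleophilicity of the silyl enol ether terminus and the pre-organised Z-triene should secure this, and the divided cell keeps the quinone away from the cathode.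

Compound list
1 | (2E,6E)-1-bromo-3,7,11-trimethyldodeca-2,6,10-triene (farnesyl bromide) | BrC/C=C(\C)CC/C=C(\C)CCC=C(C)C | starting material
2 | ethyl acetoacetate | CCOC(=O)CC(C)=O | starting material
3 | ethyl (4E,8E)-2-acetyl-5,9,13-trimethyltetradeca-4,8,12-trienoate (racemic at C2) | CCOC(=O)C(C/C=C(\C)CC/C=C(\C)CCC=C(C)C)C(C)=O | intermediate
4 | (5E,9E)-6,10,14-trimethylpentadeca-5,9,13-trien-2-one | CC(=O)CC/C=C(\C)CC/C=C(\C)CCC=C(C)C | intermediate
5 | (6S,10S)-6,10,14-trimethylpentadecan-2-one | CC(=O)CCC[C@@H](C)CCC[C@@H](C)CCCC(C)C | intermediate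
6 | diethyl (6S,10S)-6,10,14-trimethylpentadec-1-en-2-yl phosphate | C=C(OP(=O)(OCC)OCC)CCC[C@@H](C)CCC[C@@H](C)CCCC(C)C | intermediate
7 | (6S,10S)-6,10,14-trimethylpentadec-1-yne | C#CCCC[C@@H](C)CCC[C@@H](C)CCCC(C)C | intermediate
8 | ethyl 3-oxopentanoate | CCC(=O)CC(=O)OCC | starting material
9 | 1-bromobutan-2-one | CCC(=O)CBr | starting material
10 | ethyl 4-oxo-2-propanoylhexanoate (racemic at C2) | CCC(=O)CC(C(=O)CC)C(=O)OCC | intermediate
11 | ethyl 2,5-diethylfuran-3-carboxylate | CCOC(=O)c1cc(CC)oc1CC | intermediate
12 | (2,5-diethylfuran-3-yl)methanol | CCc1cc(CO)c(CC)o1 | intermediate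
13 | 3-(chloromethyl)-2,5-diethylfuran | CCc1cc(CCl)c(CC)o1 | intermediate
14 | dimethyl[(1E,6S,10S)-2,6,10,14-tetramethylpentadec-1-en-1-yl]alumane | C[Al](C)/C=C(\C)CCC[C@@H](C)CCC[C@@H](C)CCCC(C)C | intermediate
15 | 2,5-diethyl-3-[(2E,7S,11S)-3,7,11,15-tetramethylhexadec-2-en-1-yl]furan | CCc1cc(C/C=C(\C)CCC[C@@H](C)CCC[C@@H](C)CCCC(C)C)c(CC)o1 | intermediate
16 | 1,4-diethyl-5-[(2E,7S,11S)-3,7,11,15-tetramethylhexadec-2-en-1-yl]-2,3,7-trioxabicyclo[2.2.1]hept-5-ene (both bridgehead diastereomers) | CCC12OOC(CC)(O1)C=C2C/C=C(\C)CCC[C@@H](C)CCC[C@@H](C)CCCC(C)C | intermediate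
17 | (4Z)-4-[(2E,7S,11S)-3,7,11,15-tetramethylhexadec-2-en-1-yl]oct-4-ene-3,6-dione | CCC(=O)/C(C/C=C(\C)CCC[C@@H](C)CCC[C@@H](C)CCCC(C)C)=C\C(=O)CC | intermediate
18 | (2Z,4Z,6Z)-3,6-bis(tert-butyldimethylsilyloxy)-4-[(2E,7S,11S)-3,7,11,15-tetramethylhexadec-2-en-1-yl]octa-2,4,6-triene | C/C=C(\O[Si](C)(C)C(C)(C)C)/C(C/C=C(\C)CCC[C@@H](C)CCC[C@@H](C)CCCC(C)C)=C\C(O[Si](C)(C)C(C)(C)C)=C\C | intermediate
19 | 2,3-dimethyl-5-[(2E,7S,11S)-3,7,11,15-tetramethylhexadec-2-en-1-yl]cyclohex-5-ene-1,4-dione (cis and trans at C2/C3, both lost on enolization) | CC1C(C)C(=O)C(C/C=C(\C)CCC[C@@H](C)CCC[C@@H](C)CCCC(C)C)=CC1=O | intermediate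
20 | 2,3-dimethyl-5-[(2E,7S,11S)-3,7,11,15-tetramethylhexadec-2-en-1-yl]benzene-1,4-diol | Cc1c(C)c(O)c(C/C=C(\C)CCC[C@@H](C)CCC[C@@H](C)CCCC(C)C)cc1O | intermediate
21 | 2,3-dimethyl-5-[(2E,7S,11S)-3,7,11,15-tetramethylhexadec-2-en-1-yl]cyclohexa-2,5-diene-1,4-dione | CC1=C(C)C(=O)C(C/C=C(\C)CCC[C@@H](C)CCC[C@@H](C)CCCC(C)C)=CC1=O | target

Total step count: 10. Longest linear sequence: 7 steps (steps 1, 2, 3, 7, 8, 9, 10; the furan branch, steps 4, 5, 6, 7, 8, 9, 10, is equally long).

Steps most likely to fail

Step 10. The radical cation may be diverted before its two termini meet: 5-exo capture by the side-chain alkene, proton loss from the doubly allylic CH2, or rotation about the central alkene followed by solvolysis back to an enedione. The fallback sets out from 18 and forms the same C2–C3 bond without electron transfer. Heating in toluene at 110 °C should bring about thermal disrotatory 6π electrocyclization of the Z-triene to the cis-5,6-dimethylcyclohexa-1,3-diene bis(silyl ether) F1. DDQ (CH2Cl2, 0 °C) then dehydrogenates it to the hydroquinone bis(silyl ether) F2. Oxidative desilylation with (NH4)2Ce(NO3)6 in MeCN/H2O at 0 °C comes back to the route at 21.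

Step 9. Enolization may go astray by deprotonation at the doubly allylic side-chain CH2 instead of the ethyl groups, or the amine may isomerize the (Z)-enedione to the (E)-isomer before silylation. The fallback sets out from 17 and avoids the silyl ether altogether. LiN(SiMe3)2 (2.2 equiv, THF, −78 °C) removes the two ethyl α-protons under kinetic control to give the dilithium bis(enolate) F3 (enolate geometry immaterial). Anhydrous CuCl2 (2.2 equiv, DMF, −78 °C → 0 °C) then couples the two enolate carbons oxidatively in the same flask, a known intramolecular oxidative enolate coupling to 1,4-diketones. The ene-dione 19 so formed enolizes to hydroquinone 20, and Ag2O in Et2O takes the crude material to 21, where the fallback comes back to the route.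

Step 7. The electron-rich furylmethyl chloride may ionize under the Lewis-acidic aluminium species, so that methyl transfer or oligomerization takes the place of cross-coupling. The fallback sets out from 7 and 13 and reverses the polarity of the union. Alkenylalane 14, made as before, is cleaved with I2 (THF, −30 °C) with retention to the (E)-alkenyl iodide F4. Chloride 13 is inserted with Zn dust and LiCl (THF, 25 °C) to the furylmethylzinc chloride F5. Pd(PPh3)4-catalysed Negishi coupling of F4 with F5 (THF, 25 °C) comes back to the route at 15.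

Further compounds
F1 | step 10 | cis-1,4-bis(tert-butyldimethylsilyloxy)-5,6-dimethyl-2-[(2E,7S,11S)-3,7,11,15-tetramethylhexadec-2-en-1-yl]cyclohexa-1,3-diene (both cis diastereomers; ring centers left undefined, both are lost in the next operation) | CC1C(C)C(O[Si](C)(C)C(C)(C)C)=C(C/C=C(\C)CCC[C@@H](C)CCC[C@@H](C)CCCC(C)C)C=C1O[Si](C)(C)C(C)(C)C
F2 | step 10 | 1,4-bis(tert-butyldimethylsilyloxy)-2,3-dimethyl-5-[(2E,7S,11S)-3,7,11,15-tetramethylhexadec-2-en-1-yl]benzene | Cc1c(C)c(O[Si](C)(C)C(C)(C)C)c(C/C=C(\C)CCC[C@@H](C)CCC[C@@H](C)CCCC(C)C)cc1O[Si](C)(C)C(C)(C)C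
F3 | step 9 | dilithium (2Z,4Z,6Z)-4-[(2E,7S,11S)-3,7,11,15-tetramethylhexadec-2-en-1-yl]octa-2,4,6-triene-3,6-bis(olate) | C/C=C(\O[Li])/C(C/C=C(\C)CCC[C@@H](C)CCC[C@@H](C)CCCC(C)C)=C\C(O[Li])=C\C
F4 | step 7 | (1E,6S,10S)-1-iodo-2,6,10,14-tetramethylpentadec-1-ene | I/C=C(\C)CCC[C@@H](C)CCC[C@@H](C)CCCC(C)C
F5 | step 7 | [(2,5-diethylfuran-3-yl)methyl]zinc chloride | CCc1cc(C[Zn]Cl)c(CC)o1
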